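**Retrosynthetic overview**
1. The plan rests on one feature: C5 bears a hydroxyl on the carbon beta to both the C4 carbonyl and C8a (through C4a). C5–O and O1–C2 of the pyranone ring (O1, C2, C3, C4, C4a, C8a) are therefore cut together, leaving a C4a=C5 alkylidene 1,3-dicarbonyl (a 2-alkynoyl cyclohexenone) and 4-methoxybenzyl alcohol.
2. The alkynoyl group is cut at C4a–C4 (alkenyl iodide plus 5-phenylpent-2-ynal, then oxidation). The enone goes back to a 1-bromo-1,3-diene by singlet-oxygen chemistry, which supplies the C8a carbonyl (from C–Br) and the C6 oxygen trans to C7–O.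
3. The C8 aryl ether is cut at O–C(aryl) (O-arylation with retention by a chromonyl iodonium salt), so the cis C7/C8 oxygens are those of (1S,2S)-3-bromocyclohexa-3,5-diene-1,2-diol.
4. The arylating chromone is cut at O1–C2 and C3–C4 to 2'-hydroxy-4'-methoxyacetophenone and ethyl 3-phenylpropanoate.
5. Ring order: pyranone of the upper chromone (step 2), carbocycle taken from the chiral pool, pyranone of the tetrahydrochromone last (step 12).

Key step: step 12

Remark: carbocycle atoms carry their target numbers (C4a, C5–C8, C8a) throughout; Ar = 7-methoxy-4-oxo-2-(2-phenylethyl)-4H-chromen-6-yl, TDS = dimethyl(2,3-dimethylbutan-2-yl)silyl, TBS = tert-butyldimethylsilyl, PMB = 4-methoxybenzyl; the carbinol centre made in the Nozaki–Hiyama–Kishi step is carried as an epimer mixture because the following oxidation removes it.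

**Step 1**
Reactants: 1 2'-hydroxy-4'-methoxyacetophenone
Product: 2 1-(2-hydroxy-5-iodo-4-methoxyphenyl)ethan-1-one
Conditions: NIS, TFA (cat.), MeCN, rt
Reagents that add atoms: N-iodosuccinimide, O=C1CCC(=O)N1I
Why: Electrophilic aromatic iodination should occur at C5', which is para to the free phenol and ortho to the methoxy group, because C3' is flanked by both oxygen substituents; this carbon becomes C6 of the chromone.

**Step 2**
Reactants: 2 1-(2-hydroxy-5-iodo-4-methoxyphenyl)ethan-1-one, 3 ethyl 3-phenylpropanoate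
Product: 5 6-iodo-7-methoxy-2-(2-phenylethyl)-4H-chromen-4-one, via 1,3-diketone 4 (not isolated)
Conditions: NaH (4 equiv), THF, reflux; then conc. HCl, MeOH, reflux
Reagents that add atoms: none
Why: Claisen condensation of the acetophenone dianion with the ester gives the 1,3-diketone and acid-catalysed cyclodehydration closes the pyranone (the classical 2-alkylchromone synthesis), the aryl iodide being inert to both stages.

**Step 3**
Reactants: 5 6-iodo-7-methoxy-2-(2-phenylethyl)-4H-chromen-4-one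
Product: 7 Ar(2,4,6-trimethoxyphenyl)iodonium 4-toluenesulfonate, via hydroxy(tosyloxy)iodoarene 6 (not isolated)
Conditions: mCPBA, TsOH·H2O, MeCN, 77 °C; then 1,3,5-trimethoxybenzene, 77 °C to rt
Reagents that add atoms: 1,3,5-trimethoxybenzene, COc1cc(OC)cc(OC)c1; 4-toluenesulfonic acid, Cc1ccc(S(=O)(=O)O)cc1
Why: One-pot oxidation of the aryl iodide to the hydroxy(tosyloxy) trivalent-iodine species followed by electrophilic substitution of the very electron-rich trimethoxybenzene is an established route to unsymmetrical diaryliodonium salts in which the trimethoxyphenyl group is the non-transferred ligand.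

**Step 4**
Reactants: 8 (1S,2S)-3-bromocyclohexa-3,5-diene-1,2-diol
Product: 9 (1S,6S)-2-bromo-6-(TDS-oxy)cyclohexa-2,4-dien-1-ol
Conditions: TDSCl, imidazole, DMF, −20 to 0 °C
Reagents that add atoms: chloro(dimethyl)(2,3-dimethylbutan-2-yl)silane, CC(C)C(C)(C)[Si](C)(C)Cl
Why: Regioselective silylation with a bulky chlorosilane should take the O7 hydroxyl, which is distal to bromine and flanked only by a CH=, and leave the O8 hydroxyl next to the C–Br carbon free; no stereocentre is touched.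

**Step 5**
Reactants: 9 (1S,6S)-2-bromo-6-(TDS-oxy)cyclohexa-2,4-dien-1-ol, 7 Ar(2,4,6-trimethoxyphenyl)iodonium 4-toluenesulfonate
Product: 10 6-{[(1S,6S)-2-bromo-6-(TDS-oxy)cyclohexa-2,4-dien-1-yl]oxy}-7-methoxy-2-(2-phenylethyl)-4H-chromen-4-one
Conditions: t-BuONa, toluene, 0 °C; then 7, 0 °C to rt
Reagents that add atoms: none
Why: O-arylation of a secondary sodium alkoxide with a diaryliodonium salt (ligand exchange at trivalent iodine, then ligand coupling) forms the aryl ether without breaking the C8–O bond, so C8 keeps its configuration; the chromonyl group should transfer because trimethoxyphenyl is the more electron-rich ligand, and a silyl shift is disfavoured because O8 is the more hindered and more acidic oxygen.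

**Step 6**
Reactants: 10 6-{[(1S,6S)-2-bromo-6-(TDS-oxy)cyclohexa-2,4-dien-1-yl]oxy}-7-methoxy-2-(2-phenylethyl)-4H-chromen-4-one
Product: 13 (4R,5S,6S)-6-(Ar-oxy)-4-hydroxy-5-(TDS-oxy)cyclohex-2-en-1-one, via endoperoxide 11 (not isolated), via C8a bromohydrin 12 (not isolated)
Conditions: O2, tetraphenylporphyrin (cat.), visible light, CH2Cl2, −78 °C; then thiourea, NaHCO3, MeOH, −78 °C to rt
Reagents that add atoms: oxygen, O=O
Why: Singlet oxygen should add [4+2] across C8a and C6 on the diene face opposite to the cis C7/C8 substituents, thiourea then reduces the O–O bond and the C8a bromohydrin collapses to the ketone, which sets C6–OH trans to C7–O and gives the 4-hydroxy enone as known for halodiene diol derivatives.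

**Step 7**
Reactants: 13 (4R,5S,6S)-6-(Ar-oxy)-4-hydroxy-5-(TDS-oxy)cyclohex-2-en-1-one
Product: 14 (4R,5R,6S)-6-(Ar-oxy)-4-(TBS-oxy)-5-(TDS-oxy)cyclohex-2-en-1-one
Conditions: TBSOTf, 2,6-lutidine, CH2Cl2, −78 °C
Reagents that add atoms: tert-butyldimethylsilyl trifluoromethanesulfonate, CC(C)(C)[Si](C)(C)OS(=O)(=O)C(F)(F)F
Why: Silylation of the allylic C6 hydroxyl with a silyl triflate and a hindered, non-nucleophilic base is fast at low temperature and avoids base-induced beta-elimination next to the ketone.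

**Step 8**
Reactants: 14 (4R,5R,6S)-6-(Ar-oxy)-4-(TBS-oxy)-5-(TDS-oxy)cyclohex-2-en-1-one
Product: 15 (4R,5R,6S)-6-(Ar-oxy)-4-(TBS-oxy)-5-(TDS-oxy)-2-iodocyclohex-2-en-1-one
Conditions: I2, pyridine, DMAP (cat.), CH2Cl2, 0 °C to rt
Reagents that add atoms: iodine, II
Why: Johnson alpha-iodination (conjugate addition of the pyridine base, iodination of the enolate at C4a, elimination) is routine for gamma-silyloxy cyclohexenones; the 2-substituted chromone should not react because its beta carbon is fully substituted.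

**Step 9**
Reactants: 16 4-phenyl-1-butyne
Product: 18 5-phenylpent-2-ynal, via lithium acetylide 17 (not isolated)
Conditions: n-BuLi, THF, −78 °C; DMF, −78 to 0 °C; reverse quench into aq. KH2PO4
Reagents that add atoms: N,N-dimethylformamide, CN(C)C=O
Why: Formylation of a lithium acetylide with DMF is a standard ynal synthesis, and the phosphate-buffered reverse quench keeps the liberated dimethylamine from adding to the ynal.

**Step 10**
Reactants: 15 (4R,5R,6S)-6-(Ar-oxy)-4-(TBS-oxy)-5-(TDS-oxy)-2-iodocyclohex-2-en-1-one, 18 5-phenylpent-2-ynal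
Product: 19 (4R,5R,6S)-6-(Ar-oxy)-4-(TBS-oxy)-5-(TDS-oxy)-2-(1-hydroxy-5-phenylpent-2-yn-1-yl)cyclohex-2-en-1-one (both carbinol epimers)
Conditions: CrCl2 (4 equiv), NiCl2 (2 mol %), DMF, rt
Reagents that add atoms: none
Why: In the Nozaki–Hiyama–Kishi reaction zerovalent nickel inserts into the alkenyl C–I bond, the alkenyl group passes to chromium and adds 1,2 to the aldehyde only, under neutral conditions that ketones, chromones and silyl ethers tolerate; the new carbinol centre is not controlled and need not be.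

**Step 11**
Reactants: 19 (4R,5R,6S)-6-(Ar-oxy)-4-(TBS-oxy)-5-(TDS-oxy)-2-(1-hydroxy-5-phenylpent-2-yn-1-yl)cyclohex-2-en-1-one
Product: 20 (4R,5R,6S)-6-(Ar-oxy)-4-(TBS-oxy)-5-(TDS-oxy)-2-(5-phenylpent-2-ynoyl)cyclohex-2-en-1-one
Conditions: Dess–Martin periodinane, CH2Cl2, 0 °C to rt; filtered through a short silica pad and used at once
Reagents that add atoms: none
Why: Dess–Martin oxidation of a doubly activated secondary alcohol is the usual base-free way to turn Baylis–Hillman-type adducts into 2-acyl enones, so the base-sensitive alkylidene 1,3-dicarbonyl first appears in a medium containing no base and no nucleophile.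

**Step 12**
Reactants: 20 (4R,5R,6S)-6-(Ar-oxy)-4-(TBS-oxy)-5-(TDS-oxy)-2-(5-phenylpent-2-ynoyl)cyclohex-2-en-1-one, 21 4-methoxybenzyl alcohol
Product: 23 (5S,6R,7R,8S)-8-(Ar-oxy)-6-(TBS-oxy)-7-(TDS-oxy)-5-(PMB-oxy)-2-(2-phenylethyl)-5,6,7,8-tetrahydro-4H-chromen-4-one, via C5 ether enolate 22 (not isolated)
Conditions: 21 (3 equiv), Cs2CO3 (10 mol %), 4 Å MS, THF, −20 °C to rt
Reagents that add atoms: none
Why: Proposed new method: caesium 4-methoxybenzyl oxide adds reversibly to C5, the beta carbon of the C4a=C5 alkene activated by both the C8a and the C4 carbonyl, and the resulting 1,3-diketone enolate 22 attacks the ynone terminus C2 through its C8a oxygen, the vinyl anion being protonated by the alcohol so that the base turns over. The closest known reaction types are the base-catalysed oxa-Michael addition of alcohols to alkylidene 1,3-dicarbonyl compounds and the cyclisation of alkynyl 1,3-diketones and 2-hydroxyaryl ynones to 4-pyranones and chromones, whose union on an alkynoyl cyclohexenone has not been shown. The pyranone ring (O1, C2, C3, C4, C4a, C8a) closes 6-endo-dig, which is the Michael-type attack at the ynone beta carbon, whereas 5-exo closure would need attack at the alpha carbon and would give a non-stabilised vinyl anion. The new stereocentre C5 is controlled by the C6 silyloxy group: with the trans C6/C7 bis-silyl ether diaxial the alkoxide should enter axially and anti to the pseudoaxial C6–O bond, as conjugate additions to 4-silyloxycyclohexenones do, and because addition is reversible while pyranone formation is not, the adduct that closes is drained from the equilibrium. The step needs site selectivity for C5 over C2 of the ynone (secured by the double activation of C5), addition faster than gamma-deprotonation at C6 (secured by excess alcohol, catalytic base and low temperature) and an intact C8 centre (its hydrogen loses acidity once the C8a carbonyl has become an enolate and then a ring oxygen).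

**Step 13**
Reactants: 23 (5S,6R,7R,8S)-8-(Ar-oxy)-6-(TBS-oxy)-7-(TDS-oxy)-5-(PMB-oxy)-2-(2-phenylethyl)-5,6,7,8-tetrahydro-4H-chromen-4-one
Product: 24 (5S,6R,7R,8S)-8-(Ar-oxy)-6-(TBS-oxy)-7-(TDS-oxy)-5-hydroxy-2-(2-phenylethyl)-5,6,7,8-tetrahydro-4H-chromen-4-one
Conditions: DDQ, CH2Cl2/pH 7 phosphate buffer (10:1), 0 °C
Reagents that add atoms: none
Why: Oxidative cleavage of a 4-methoxybenzyl ether by DDQ proceeds by hydride abstraction from the electron-rich benzylic position and hydrolysis, leaves the C5–O bond and hence the C5 configuration untouched and should not affect silyl ethers or the chromone rings.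

**Step 14**
Reactants: 24 (5S,6R,7R,8S)-8-(Ar-oxy)-6-(TBS-oxy)-7-(TDS-oxy)-5-hydroxy-2-(2-phenylethyl)-5,6,7,8-tetrahydro-4H-chromen-4-one
Product: 25 (5S,6R,7S,8S)-5,6,7-trihydroxy-8-(Ar-oxy)-2-(2-phenylethyl)-5,6,7,8-tetrahydro-4H-chromen-4-one (CNP0125425.2)
Conditions: HF·pyridine, pyridine, THF, 0 °C to rt
Reagents that add atoms: none
Why: Fluoride desilylation buffered with pyridine removes both secondary silyl ethers by attack at silicon only, avoiding strong acid (ionisation at C5) and strong base (retro-aldol or epimerisation), so all four stereocentres should be retained.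

**Compound list**
1 | 2'-hydroxy-4'-methoxyacetophenone | CC(=O)c1ccc(OC)cc1O | starting material
2 | 1-(2-hydroxy-5-iodo-4-methoxyphenyl)ethan-1-one | CC(=O)c1cc(I)c(OC)cc1O | intermediate
3 | ethyl 3-phenylpropanoate | CCOC(=O)CCc1ccccc1 | starting material
4 | 1-(2-hydroxy-5-iodo-4-methoxyphenyl)-5-phenylpentane-1,3-dione | O=C(CC(=O)CCc1ccccc1)c1cc(I)c(OC)cc1O | intermediate
5 | 6-iodo-7-methoxy-2-(2-phenylethyl)-4H-chromen-4-one | COc1cc2oc(CCc3ccccc3)cc(=O)c2cc1I | intermediate
6 | 6-[hydroxy(tosyloxy)iodo]-7-methoxy-2-(2-phenylethyl)-4H-chromen-4-one | COc1cc2oc(CCc3ccccc3)cc(=O)c2cc1I(O)OS(=O)(=O)c1ccc(C)cc1 | intermediate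
7 | [7-methoxy-4-oxo-2-(2-phenylethyl)-4H-chromen-6-yl](2,4,6-trimethoxyphenyl)iodonium 4-toluenesulfonate | COc1cc2oc(CCc3ccccc3)cc(=O)c2cc1[I+]c1c(OC)cc(OC)cc1OC.Cc1ccc(S(=O)(=O)[O-])cc1 | intermediate
8 | (1S,2S)-3-bromocyclohexa-3,5-diene-1,2-diol | O[C@H]1C=CC=C(Br)[C@H]1O | starting material
9 | (1S,6S)-2-bromo-6-{[dimethyl(2,3-dimethylbutan-2-yl)silyl]oxy}cyclohexa-2,4-dien-1-ol | CC(C)C(C)(C)[Si](C)(C)O[C@H]1C=CC=C(Br)[C@H]1O | intermediate
10 | 6-{[(1S,6S)-2-bromo-6-(TDS-oxy)cyclohexa-2,4-dien-1-yl]oxy}-7-methoxy-2-(2-phenylethyl)-4H-chromen-4-one | COc1cc2oc(CCc3ccccc3)cc(=O)c2cc1O[C@@H]1C(Br)=CC=C[C@@H]1O[Si](C)(C)C(C)(C)C(C)C | intermediate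
11 | endoperoxide: 1-bromo-2,3-dioxabicyclo[2.2.2]oct-5-ene with O–O bridging C8a and C6 on the face opposite to the C8 aryloxy and C7 TDS-oxy groups | COc1cc2oc(CCc3ccccc3)cc(=O)c2cc1O[C@@H]1[C@]2(Br)C=C[C@@H](OO2)[C@@H]1O[Si](C)(C)C(C)(C)C(C)C | intermediate
12 | C8a bromohydrin: 1-bromocyclohex-2-ene-1,4-diol with the C8 aryloxy and C7 TDS-oxy groups, both hydroxyls trans to them | COc1cc2oc(CCc3ccccc3)cc(=O)c2cc1O[C@@H]1[C@](O)(Br)C=C[C@@H](O)[C@@H]1O[Si](C)(C)C(C)(C)C(C)C | intermediate
13 | (4R,5S,6S)-6-(Ar-oxy)-4-hydroxy-5-(TDS-oxy)cyclohex-2-en-1-one | COc1cc2oc(CCc3ccccc3)cc(=O)c2cc1O[C@@H]1C(=O)C=C[C@@H](O)[C@@H]1O[Si](C)(C)C(C)(C)C(C)C | intermediate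
14 | (4R,5R,6S)-6-(Ar-oxy)-4-(TBS-oxy)-5-(TDS-oxy)cyclohex-2-en-1-one | COc1cc2oc(CCc3ccccc3)cc(=O)c2cc1O[C@@H]1C(=O)C=C[C@@H](O[Si](C)(C)C(C)(C)C)[C@@H]1O[Si](C)(C)C(C)(C)C(C)C | intermediate
15 | (4R,5R,6S)-6-(Ar-oxy)-4-(TBS-oxy)-5-(TDS-oxy)-2-iodocyclohex-2-en-1-one | COc1cc2oc(CCc3ccccc3)cc(=O)c2cc1O[C@@H]1C(=O)C(I)=C[C@@H](O[Si](C)(C)C(C)(C)C)[C@@H]1O[Si](C)(C)C(C)(C)C(C)C | intermediate
16 | 4-phenyl-1-butyne | C#CCCc1ccccc1 | starting material
17 | lithium 4-phenylbut-1-yn-1-ide | [Li]C#CCCc1ccccc1 | intermediate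
18 | 5-phenylpent-2-ynal | O=CC#CCCc1ccccc1 | intermediate
19 | (4R,5R,6S)-6-(Ar-oxy)-4-(TBS-oxy)-5-(TDS-oxy)-2-(1-hydroxy-5-phenylpent-2-yn-1-yl)cyclohex-2-en-1-one, both carbinol epimers | COc1cc2oc(CCc3ccccc3)cc(=O)c2cc1O[C@@H]1C(=O)C(C(O)C#CCCc2ccccc2)=C[C@@H](O[Si](C)(C)C(C)(C)C)[C@@H]1O[Si](C)(C)C(C)(C)C(C)C | intermediate
20 | (4R,5R,6S)-6-(Ar-oxy)-4-(TBS-oxy)-5-(TDS-oxy)-2-(5-phenylpent-2-ynoyl)cyclohex-2-en-1-one | COc1cc2oc(CCc3ccccc3)cc(=O)c2cc1O[C@@H]1C(=O)C(C(=O)C#CCCc2ccccc2)=C[C@@H](O[Si](C)(C)C(C)(C)C)[C@@H]1O[Si](C)(C)C(C)(C)C(C)C | intermediate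
21 | 4-methoxybenzyl alcohol | COc1ccc(CO)cc1 | starting material
22 | caesium enolate of the C5 4-methoxybenzyl ether adduct, drawn as its enol: C5–OPMB trans to C6–OTBS, C8a enol, C4a alkynoyl | COc1cc2oc(CCc3ccccc3)cc(=O)c2cc1O[C@@H]1C(O)=C(C(=O)C#CCCc2ccccc2)[C@H](OCc2ccc(OC)cc2)[C@@H](O[Si](C)(C)C(C)(C)C)[C@@H]1O[Si](C)(C)C(C)(C)C(C)C | intermediate
23 | (5S,6R,7R,8S)-8-(Ar-oxy)-6-(TBS-oxy)-7-(TDS-oxy)-5-(PMB-oxy)-2-(2-phenylethyl)-5,6,7,8-tetrahydro-4H-chromen-4-one | COc1cc2oc(CCc3ccccc3)cc(=O)c2cc1O[C@@H]1c2oc(CCc3ccccc3)cc(=O)c2[C@H](OCc2ccc(OC)cc2)[C@@H](O[Si](C)(C)C(C)(C)C)[C@@H]1O[Si](C)(C)C(C)(C)C(C)C | intermediate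
24 | (5S,6R,7R,8S)-8-(Ar-oxy)-6-(TBS-oxy)-7-(TDS-oxy)-5-hydroxy-2-(2-phenylethyl)-5,6,7,8-tetrahydro-4H-chromen-4-one | COc1cc2oc(CCc3ccccc3)cc(=O)c2cc1O[C@@H]1c2oc(CCc3ccccc3)cc(=O)c2[C@H](O)[C@@H](O[Si](C)(C)C(C)(C)C)[C@@H]1O[Si](C)(C)C(C)(C)C(C)C | intermediate
25 | (5S,6R,7S,8S)-5,6,7-trihydroxy-8-{[7-methoxy-4-oxo-2-(2-phenylethyl)-4H-chromen-6-yl]oxy}-2-(2-phenylethyl)-5,6,7,8-tetrahydro-4H-chromen-4-one | COc1cc2oc(CCc3ccccc3)cc(=O)c2cc1O[C@@H]1c2oc(CCc3ccccc3)cc(=O)c2[C@H](O)[C@@H](O)[C@@H]1O | target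

**Step count and risks**
Total step count: 14. Longest linear sequence: 12 steps (steps 1–3, 5–8 and 10–14, from compound 1).

Steps most likely to fail:

1. Step 12 (key step). Deprotonation at C6, which is gamma to both carbonyls, followed by loss of the C7 silyloxy group and aromatisation may outrun alkoxide addition; the alkoxide may enter syn to the C6 silyloxy group; closure may go 5-exo. The fallback uses known chemistry, sets out from enone 14 and returns to the route at 22, which is then closed to 23. Enone 14 is epoxidised under Weitz–Scheffer conditions (H2O2, cat. NaOH, MeOH, 0 °C), anti to the C6 silyloxy group, to give the 4a,5-epoxy ketone F1. Reductive opening of the C4a–O bond with PhSeSePh/NaBH4/AcOH in EtOH gives the 5-hydroxy ketone F2. 4-Methoxybenzyl trichloroacetimidate with catalytic Sc(OTf)3 gives the 5-O-PMB ketone F3. Kinetic deprotonation at the C4a methylene with LiHMDS at −78 °C and aldol addition to ynal 18 gives the aldol adduct F4. Dess–Martin oxidation then gives 22, this time isolated as the enolised 1,3-diketone, and its closure to 23 with catalytic Cs2CO3 or AuCl3 is the known 6-endo-dig cyclisation of alkynyl 1,3-diketones to 4-pyranones.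

2. Step 5. The alkoxide may be oxidised by the iodonium salt (hydride loss from C8 and aromatisation), the silyl group may migrate from O7 to O8 under base, or the fairly electron-rich chromonyl group may transfer slowly. The fallback sets out from aryl iodide 5 and alcohol 9 and returns at 10. Miyaura borylation of 5 (B2pin2, PdCl2(dppf), KOAc, dioxane, 80 °C) gives the pinacol boronate F5. KHF2 in aqueous MeOH gives the potassium trifluoroborate F6. A Chan–Lam–Evans coupling of F6 with 9 under strong-base-free conditions (Cu(OAc)2, DMAP, 4 Å MS, O2, CH2Cl2, rt) then forms the same C8–O–aryl bond with retention.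

3. Step 10. The C–I bond may be reduced without addition, or addition of the hindered alkenylchromium species may be so slow that the ynal is consumed in other ways. The fallback sets out from iodoenone 15 and alkyne 16 and returns at 20: a copper-free carbonylative Sonogashira coupling (PdCl2(PPh3)2, CO, i-Pr2NEt, THF, rt) builds the alkynoyl group directly and skips 19 and the oxidation.

**Further compounds**
F1 | step 12 | 4a,5-epoxy ketone: 2,3-epoxycyclohexanone bearing C6–OTBS, C7–OTDS and C8–OAr, oxirane trans to C6–OTBS | COc1cc2oc(CCc3ccccc3)cc(=O)c2cc1O[C@@H]1C(=O)[C@@H]2O[C@@H]2[C@@H](O[Si](C)(C)C(C)(C)C)[C@@H]1O[Si](C)(C)C(C)(C)C(C)C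
F2 | step 12 | 5-hydroxy ketone: 3-hydroxycyclohexanone bearing C6–OTBS, C7–OTDS and C8–OAr, C5–OH trans to C6–OTBS | COc1cc2oc(CCc3ccccc3)cc(=O)c2cc1O[C@@H]1C(=O)C[C@H](O)[C@@H](O[Si](C)(C)C(C)(C)C)[C@@H]1O[Si](C)(C)C(C)(C)C(C)C
F3 | step 12 | 5-O-PMB ketone: 4-methoxybenzyl ether of F2 | COc1cc2oc(CCc3ccccc3)cc(=O)c2cc1O[C@@H]1C(=O)C[C@H](OCc2ccc(OC)cc2)[C@@H](O[Si](C)(C)C(C)(C)C)[C@@H]1O[Si](C)(C)C(C)(C)C(C)C
F4 | step 12 | aldol adduct: C4a-(1-hydroxy-5-phenylpent-2-yn-1-yl) derivative of F3, epimer mixture at C4a and the carbinol carbon | COc1cc2oc(CCc3ccccc3)cc(=O)c2cc1O[C@@H]1C(=O)C(C(O)C#CCCc2ccccc2)[C@H](OCc2ccc(OC)cc2)[C@@H](O[Si](C)(C)C(C)(C)C)[C@@H]1O[Si](C)(C)C(C)(C)C(C)C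
F5 | step 5 | 7-methoxy-2-(2-phenylethyl)-6-(4,4,5,5-tetramethyl-1,3,2-dioxaborolan-2-yl)-4H-chromen-4-one | COc1cc2oc(CCc3ccccc3)cc(=O)c2cc1B1OC(C)(C)C(C)(C)O1
F6 | step 5 | potassium trifluoro[7-methoxy-4-oxo-2-(2-phenylethyl)-4H-chromen-6-yl]borate | COc1cc2oc(CCc3ccccc3)cc(=O)c2cc1[B-](F)(F)F.[K+]
F0 | step 10 | none | none
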